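**Early times.** After 60.0 min, the substrate stood at 94.8% of its charge in the amber run and 94.1% in the grey run, though amber held 0.75 M and grey 1 M. Open intermediate had reached 5.4% and 5.8%, while the largest target reading, 0.4%, lay near the scatter. From the mean of the two substrate readings I read 0.0571 h⁻¹. This is the release constant, the first-order rate constant of substrate opening: the fraction of the substrate present that opens per hour.

| flask | substrate | solid partner | remark | time |
|---|---|---|---|---|
| amber | 0.75 M | 0.12 M | run made earlier |  |
| grey | 1 M | 0.12 M | run made earlier |  |
| north-east | 0.50 M | 0.120 M |  | 5.0 h |
| south | 0.50 M | 0.250 M |  | 5.0 h |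
| north-west | 0.50 M | 0.500 M |  | 5.0 h |
| south-east | 0.50 M | 1.00 M |  | 5.0 h |
| west | 0.50 M | 2.00 M |  | 5.0 h |

| run | time / min | open intermediate / % | target / % | substrate / % |
|---|---|---|---|---|
| amber | 8.00 | 0.7 | 0 | 99.2 |
| amber | 20.0 | 1.5 | 0 | 97.9 |
| amber | 40.0 | 3.6 | 0 | 96.1 |
| amber | 60.0 | 5.4 | 0 | 94.8 |
| grey | 8.00 | 0.8 | 0.3 | 99.5 |
| grey | 20.0 | 2.0 | 0.4 | 98.3 |
| grey | 40.0 | 3.4 | 0 | 96.6 |
| grey | 60.0 | 5.8 | 0.2 | 94.1 |

(readings scatter by 0.3 percentage points)

- given per volume of solution although it is solid: solid partner
- the earlier runs were read with a standard deviation of 0.3 percentage points
- at the start none of the solid partner is in solution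
- a step back or a flat step of under half a percent of the largest counts as no turn
- "hardly changes" means that all values lie within two and a half points (for a concentration: within two and a half percent of the largest)
- a step back or a flat step of under half a percent of the largest counts as no turn

1. [open intermediate] at the end for north-east, south, north-west, south-east, west, in this order
2. how the row runs (rises, then falls / hardly changes / falls all the way / falls, then rises / rises all the way)

**The curve.** I drew the released fraction, the share of the charge that has left the substrate, as one minus the exponential of the release constant times the time. Its slope starts at 0.0571 h⁻¹ in fractions of the charge. Its half-time is 12.1 h, longer than the 5.0 h run, so no knee falls inside the run. By the end the slope has eased to 0.0429 h⁻¹, and the curve stands at 24.8%, still bending slowly towards the whole charge. I committed to that figure for open intermediate and target together.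

**The forecast.** The forecast gave open intermediate by itself 22.0% of the charge in north-east and 24.8% from south to west, so its shape was rises all the way: “so the row rises slightly, then stays flat”. My figure was for the sum.

**The flask.** Open intermediate ended at 22.0% of the charge in north-east and 20.6% in each flask from south to west, so the row falls all the way.

    solid partner ⇌ fresh partner, rate k1*(cs1 - [fresh partner]) while solid is left; crystals form when [fresh partner] > cs1 (solubility = 0.260 M, k = 0.590 h⁻¹)
    open intermediate + second intermediate ⇌ target (K = 8.40 M⁻¹, k = 22.0 M⁻¹ h⁻¹)
    substrate → open intermediate (k = 0.0560 h⁻¹)
    2 second intermediate → homo product (k = 12.0 M⁻¹ h⁻¹)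
    fresh partner → second intermediate (k = 0.0960 h⁻¹)

**Release again.** Target stood at 2.49% in north-east and 3.87% in south-east. The released fraction less target gives 22.3% for north-east and 20.9% for south-east. In west after 50.0 h, the release constant gives a released fraction of 94.2%. Less the 18.7% of target, that leaves 75.5%, and the open intermediate there stood at 75.2%.

The earlier runs and the new flask were computed for substances that don't exist; scatter was added.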